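Late in a run substrate is thin and each further share of it costs more hours, while early on gas must come in for every bit of product. So I let dissolved gas stand where its feed from the gas phase equals its use at the catalyst (the steady-state approximation).

the same everywhere: gas phase 59 mM (held)
- violet: substrate 1.1 M; catalyst 54 mM; run made earlier
- blue: substrate 1.7 M; catalyst 54 mM; run made earlier
- grey: substrate 0.78 M; catalyst 81 mM; run made earlier
- flask: substrate 0.78 M; catalyst 54 mM; time 20 h

- violet (time / h: product / %, substrate / %): 2.00: 10.3, 89.1; 3.00: 15.2, 82.4; 4.00: 20.4, 79.5; 6.00: 30.7, 66.7; 10.0: 51.8, 48.0; 15.0: 72.4, 28.3; 25.0: 96.7, 6.5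
- blue (time / h: product / %, substrate / %): 2.00: 8.6, 92.8; 3.00: 10.8, 88.6; 4.00: 15.7, 85.7; 6.00: 22.0, 78.4; 10.0: 39.0, 61.6; 15.0: 55.9, 46.0; 25.0: 82.6, 17.0
- grey (time / h: product / %, substrate / %): 2.00: 15.3, 85.8; 4.00: 30.1, 68.0; 6.00: 46.5, 56.7; 12.0: 77.5, 21.1; 25.0: 96.4, 3.0

(scatter of a reading: 1 percentage point)

- at the start none of the gas is dissolved
- steps that have been proposed: gas phase <-> dissolved gas; substrate + dissolved gas + catalyst <-> catalyst + product

- gamma: doubling the transfer coefficient of the gas phase, all else as stated
- eta: doubling the amount of catalyst, all else as stated
- beta: doubling the saturation concentration of gas phase, all else as stated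

1. product at 20 h, in percent of the substrate charged
2. the change that raises the amount of product at 20 h, in percent of the substrate charged most ("none" if none brings more than 2 percentage points) (gamma / eta / beta / none)
3. amount of product at 20 h, in percent of the substrate charged, after gamma

With x the fraction of the charge left, the hours add up as two bills:

t = T·(1 − x) + b·ln(1/x)

The feed time T grows with the charge, and the catalyst time b shrinks with more catalyst. The blue run at 25.0 h and the violet run at 15.0 h give two such lines. Solved and scaled to this flask's charge, they give T = 10.1 h and b = 3.77 h. Their ratio r = 2.68 is the feed ratio, feed time over catalyst time. It tells what share of saturation is filled with dissolved gas: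

s = 1/(1 + r·x)

The wait for this balance, 0.766 h, is far shorter than 20 h. A first pass for this flask gives:

x = exp(r − t/b) = 7.30%

The weak link is that the bill lets x fall towards nothing. For the grey run it leaves 0.270% at 25.0 h, yet the reading is 3.0%, and that run shares this flask's substrate and gas. So I read the step as running back and take that reading as a floor f:

x = f + (1 − f)·exp(−(t − T(1 − x))/b) = 8.82%

I commit to 91.2% product. Halving T for gamma gives 95.4%. Eta halves b and beta halves both bills, so I choose beta.

The forecast says 92% (range 89% to 95%), a little more than my figure, with 95.8% after gamma and beta best, since “Doubling saturation halves both terms”.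

The flask gives 92.9%, and 96.7% after gamma. Beta gains most, 5.9 percentage points against 3.8 points and 4.2 points.

    gas phase ⇌ dissolved gas, rate k1*(csat - [dissolved gas]) (kL = 1.30 h⁻¹)
    substrate + dissolved gas + catalyst ⇌ catalyst + product (K = 700 M⁻¹, k = 99.0 M⁻² h⁻¹)

Read as early as 17.0 h, the answer has moved by 5 points. With 7.11% left at 20.0 h, the feed ratio gives s = 84.0%, and the flask holds dissolved gas at 85.4% of saturation.

Read at 5.0 h, the same flask is still early, so the two bills nearly merge and product is about t/(b(1 + r)) = 36.0%. The computed product is 33.7%.

(The earlier runs and the new flask come from a simulation from invented constants.)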